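**Assumption:** (2R)-2-hydroxy-3-methylbutanoic acid (the hydroxy acid of D-valine) and 2-(bromomethyl)but-1-ene are taken as catalogue chemicals. Core atoms are labelled by the azulene numbering of the target (C1 ketone, C3 tertiary carbinol, C3a, C4 ester carbinol, C6 methyl-bearing alkene carbon, C8a angular-methyl carbon).

## Retrosynthetic overview

1. Target 29 ⇐ acylation of the C4 hydroxyl of diol ketone 27 with 4-methoxybenzoyl chloride.
2. Ring B (cycloheptene, formed last) ⇐ ring-closing metathesis of diene 26; the C4 carbinol ⇐ chelation-controlled methallylation of aldehyde 24.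
3. Quaternary C8a–C8 bond ⇐ Claisen rearrangement of the allyl enol ether 20 of ring A (key step), anti to the C3a substituent.
4. C3a–C4 bond ⇐ alkoxide-directed conjugate addition of a hydroxymethyl-anion equivalent to cyclopentenone 11.
5. Ring A (cyclopentenone, formed first) ⇐ aldol condensation of keto aldehyde 10; its C3 carbinol ⇐ acid 1 by dioxolanone alkylation (self-regeneration of the stereocentre).

## Route

Step 1
Reactants: 1 (2R)-2-hydroxy-3-methylbutanoic acid; 2 2,2-dimethylpropanal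
Product: 3 (2R,5R)-2-tert-butyl-5-(propan-2-yl)-1,3-dioxolan-4-one
Conditions: TsOH·H2O (cat.), H2SO4 (cat.), pentane, reflux, Dean–Stark; crystallisation
Reagents that add atoms: 2,2-dimethylpropanal, CC(C)(C)C=O
Why: Acid-catalysed acetalisation under thermodynamic control gives the cis-dioxolanone, so the new acetal centre (2R) is set by the bought (R)-carbinol centre and stores its chirality for the next step (Seebach self-regeneration of stereocentres).

Step 2
Reactants: 3 (2R,5R)-2-tert-butyl-5-(propan-2-yl)-1,3-dioxolan-4-one; 4 2-(bromomethyl)but-1-ene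
Product: 6 (2R,5R)-2-tert-butyl-5-(2-methylidenebutyl)-5-(propan-2-yl)-1,3-dioxolan-4-one, via lithium enolate 5 (not isolated)
Conditions: LiN(iPr)2, THF, −78 °C; then 4, −78 → −30 °C
Reagents that add atoms: 2-(bromomethyl)but-1-ene, C=C(CC)CBr
Why: In this enolate alkylation the planar lithium enolate is attacked by the allylic bromide on the face anti to the tert-butyl group, which rebuilds the quaternary carbinol centre (5R) with overall retention.

Step 3
Reactants: 6 (2R,5R)-2-tert-butyl-5-(2-methylidenebutyl)-5-(propan-2-yl)-1,3-dioxolan-4-one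
Product: 7 (2R,5R)-2-tert-butyl-5-(2-methylidenebutyl)-5-(propan-2-yl)-1,3-dioxolan-4-ol (both C4 epimers)
Conditions: iBu2AlH, CH2Cl2, −78 °C; aq. potassium sodium tartrate
Reagents that add atoms: none
Why: Partial hydride reduction of the lactone-type carbonyl at low temperature stops at the cyclic hemiacetal while alkene and acetal are inert, and the new lactol centre is of no consequence because it is lost in step 4.

Step 4
Reactants: 7 (2R,5R)-2-tert-butyl-5-(2-methylidenebutyl)-5-(propan-2-yl)-1,3-dioxolan-4-ol; 8 ozone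
Product: 11 (4R)-4-hydroxy-2-methyl-4-(propan-2-yl)cyclopent-2-en-1-one, via keto lactol 9 (not isolated), via hydroxy keto aldehyde 10 (not isolated)
Conditions: O3, CH2Cl2/MeOH, −78 °C; Me2S, −78 → 23 °C; then pyrrolidine (0.3 equiv), AcOH (0.3 equiv), THF, 40 °C
Reagents that add atoms: ozone, [O-][O+]=O
Why: Ozonolysis of the 1,1-disubstituted alkene unmasks the ethyl ketone, the hemiacetal then opens with loss of pivalaldehyde, and an amine-catalysed intramolecular aldol condensation of the 1,4-keto aldehyde closes ring A, leaving the carbinol centre (no α-hydrogen) untouched.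

Step 5
Reactants: 11 (4R)-4-hydroxy-2-methyl-4-(propan-2-yl)cyclopent-2-en-1-one; 12 (chloromethyl)dimethyl(propan-2-yloxy)silane; 13 chlorotrimethylsilane
Product: 17 (3R,4R)-3-{[dimethyl(propan-2-yloxy)silyl]methyl}-2-methyl-4-(propan-2-yl)-1,4-bis[(trimethylsilyl)oxy]cyclopent-1-ene, via Grignard reagent 14 (not isolated), via chloromagnesium alkoxide 15 (not isolated), via magnesium enolate 16 (not isolated)
Conditions: 12, Mg, THF, 23 °C (gives 14); 11, tBuMgCl (1.0 equiv), THF, −78 °C; then 14 (1.5 equiv), CuBr·SMe2 (10 mol%), −78 → −30 °C; then 13, Et3N, DMPU, −30 → 23 °C; non-aqueous work-up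
Reagents that add atoms: (chloromethyl)dimethyl(propan-2-yloxy)silane, CC(C)O[Si](C)(C)CCl; chlorotrimethylsilane, C[Si](C)(C)Cl
Why: Copper-catalysed conjugate addition of the Tamao hydroxymethyl-anion equivalent occurs at C3a on the face syn to the magnesium alkoxide and anti to the larger isopropyl group (alkoxide-directed 1,4-addition), and silylation traps the regiodefined enolate together with the alkoxide.

Step 6
Reactants: 17 (3R,4R)-3-{[dimethyl(propan-2-yloxy)silyl]methyl}-2-methyl-4-(propan-2-yl)-1,4-bis[(trimethylsilyl)oxy]cyclopent-1-ene; 18 prop-2-en-1-yl 4-methylbenzenesulfonate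
Product: 21 (2R,3R,4R)-3-{[dimethyl(propan-2-yloxy)silyl]methyl}-2-methyl-4-(propan-2-yl)-2-(prop-2-en-1-yl)-4-[(trimethylsilyl)oxy]cyclopentan-1-one, via potassium enolate 19 (not isolated), via allyl enol ether 20 (not isolated)
Conditions: KOtBu (1.0 equiv), THF, −78 → 0 °C; 18, 18-crown-6, DMPU, 0 → 23 °C; then PhMe, 170 °C, sealed tube
Reagents that add atoms: prop-2-en-1-yl 4-methylbenzenesulfonate, C=CCOS(=O)(=O)c1ccc(C)cc1
Why: The crown-separated potassium enolate is O-allylated at its hindered terminus by the hard tosylate, and the Claisen rearrangement ([3,3]-sigmatropic) then delivers the allyl group suprafacially to C8a on the face anti to the adjacent silylmethyl group, setting the quaternary centre (any material allylated directly on carbon is the same compound).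

Step 7
Reactants: 21 (2R,3R,4R)-3-{[dimethyl(propan-2-yloxy)silyl]methyl}-2-methyl-4-(propan-2-yl)-2-(prop-2-en-1-yl)-4-[(trimethylsilyl)oxy]cyclopentan-1-one; 22 hydrogen peroxide
Product: 23 (2R,3S,4R)-4-hydroxy-3-(hydroxymethyl)-2-methyl-4-(propan-2-yl)-2-(prop-2-en-1-yl)cyclopentan-1-one
Conditions: KF, KHCO3, 30% aq. H2O2, THF/MeOH, 45 °C
Reagents that add atoms: hydrogen peroxide, OO
Why: Tamao–Fleming oxidation replaces the C–Si bond by C–OH at an achiral CH2 and the fluoride/methanol medium also removes the tertiary trimethylsilyl ether, while ketone and alkene are untouched.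

Step 8
Reactants: 23 (2R,3S,4R)-4-hydroxy-3-(hydroxymethyl)-2-methyl-4-(propan-2-yl)-2-(prop-2-en-1-yl)cyclopentan-1-one
Product: 24 (1R,2R,5R)-5-hydroxy-2-methyl-3-oxo-5-(propan-2-yl)-2-(prop-2-en-1-yl)cyclopentane-1-carbaldehyde
Conditions: PhI(OAc)2, TEMPO (10 mol%), CH2Cl2, 23 °C
Reagents that add atoms: none
Why: The nitroxyl-catalysed oxidation is selective for the primary alcohol (the tertiary one cannot be oxidised), and the α-centre, flanked by two fully substituted carbons, already has its more stable configuration.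

Step 9
Reactants: 24 (1R,2R,5R)-5-hydroxy-2-methyl-3-oxo-5-(propan-2-yl)-2-(prop-2-en-1-yl)cyclopentane-1-carbaldehyde; 25 tributyl(2-methylprop-2-en-1-yl)stannane
Product: 26 (2R,3S,4R)-4-hydroxy-3-[(1S)-1-hydroxy-3-methylbut-3-en-1-yl]-2-methyl-4-(propan-2-yl)-2-(prop-2-en-1-yl)cyclopentan-1-one
Conditions: MgBr2·OEt2 (3 equiv), CH2Cl2, −40 °C; then 25, −40 → 0 °C
Reagents that add atoms: tributyl(2-methylprop-2-en-1-yl)stannane, CCCC[Sn](CCCC)(CCCC)CC(C)=C
Why: In this chelation-controlled allylstannane addition (Keck type) MgBr2 bridges the cis C3 hydroxyl and the aldehyde oxygen in a six-membered chelate, so the methallyl group attacks the exposed outer face and gives the (S)-carbinol, while the hindered ketone does not react.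

Step 10
Reactants: 26 (2R,3S,4R)-4-hydroxy-3-[(1S)-1-hydroxy-3-methylbut-3-en-1-yl]-2-methyl-4-(propan-2-yl)-2-(prop-2-en-1-yl)cyclopentan-1-one
Product: 27 (3R,3aS,4S,8aR)-3,4-dihydroxy-6,8a-dimethyl-3-(propan-2-yl)-3,3a,4,5,8,8a-hexahydroazulen-1(2H)-one
Conditions: second-generation Grubbs catalyst (H2IMes)(PCy3)Cl2Ru=CHPh (5 mol%), CH2Cl2 (5 mM), 40 °C
Reagents that add atoms: none
Why: Ring-closing metathesis between the monosubstituted and the 1,1-disubstituted alkene closes the seven-membered ring B as the trisubstituted cycloalkene with loss of ethene, touching no stereocentre (the trans ring fusion was fixed in steps 5 and 6).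

Step 11
Reactants: 27 (3R,3aS,4S,8aR)-3,4-dihydroxy-6,8a-dimethyl-3-(propan-2-yl)-3,3a,4,5,8,8a-hexahydroazulen-1(2H)-one; 28 4-methoxybenzoyl chloride
Product: 29 [(3R,3aS,4S,8aR)-3-hydroxy-6,8a-dimethyl-1-oxo-3-(propan-2-yl)-1,2,3,3a,4,5,8,8a-octahydroazulen-4-yl] 4-methoxybenzoate
Conditions: 28, Et3N, DMAP (cat.), CH2Cl2, 0 → 23 °C
Reagents that add atoms: 4-methoxybenzoyl chloride, COc1ccc(cc1)C(Cl)=O
Why: Nucleophile-catalysed acylation esterifies the secondary C4 hydroxyl with retention, because the tertiary C3 hydroxyl is too hindered to react.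

## Compound list

1 | (2R)-2-hydroxy-3-methylbutanoic acid | CC(C)[C@@H](O)C(=O)O | starting material
2 | 2,2-dimethylpropanal | CC(C)(C)C=O | starting material
3 | (2R,5R)-2-tert-butyl-5-(propan-2-yl)-1,3-dioxolan-4-one | CC(C)[C@H]1O[C@@H](C(C)(C)C)OC1=O | intermediate
4 | 2-(bromomethyl)but-1-ene | C=C(CC)CBr | starting material
5 | lithium (2R)-2-tert-butyl-5-(propan-2-yl)-1,3-dioxol-4-olate | CC(C)C1=C([O-])O[C@H](C(C)(C)C)O1.[Li+] | intermediate
6 | (2R,5R)-2-tert-butyl-5-(2-methylidenebutyl)-5-(propan-2-yl)-1,3-dioxolan-4-one | CC(C)[C@@]1(CC(=C)CC)O[C@@H](C(C)(C)C)OC1=O | intermediate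
7 | (2R,5R)-2-tert-butyl-5-(2-methylidenebutyl)-5-(propan-2-yl)-1,3-dioxolan-4-ol (both C4 epimers) | CC(C)[C@@]1(CC(=C)CC)O[C@@H](C(C)(C)C)OC1O | intermediate
8 | ozone | [O-][O+]=O | starting material
9 | 1-[(2R,4R)-2-tert-butyl-5-hydroxy-4-(propan-2-yl)-1,3-dioxolan-4-yl]butan-2-one | CC(C)[C@@]1(CC(=O)CC)O[C@@H](C(C)(C)C)OC1O | intermediate
10 | (2R)-2-hydroxy-4-oxo-2-(propan-2-yl)hexanal | CC(C)[C@](O)(CC(=O)CC)C=O | intermediate
11 | (4R)-4-hydroxy-2-methyl-4-(propan-2-yl)cyclopent-2-en-1-one | CC1=C[C@](O)(C(C)C)CC1=O | intermediate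
12 | (chloromethyl)dimethyl(propan-2-yloxy)silane | CC(C)O[Si](C)(C)CCl | starting material
13 | chlorotrimethylsilane | C[Si](C)(C)Cl | starting material
14 | {[dimethyl(propan-2-yloxy)silyl]methyl}magnesium chloride | CC(C)O[Si](C)(C)C[Mg]Cl | intermediate
15 | chloromagnesium (1R)-3-methyl-4-oxo-1-(propan-2-yl)cyclopent-2-en-1-olate | CC1=C[C@](O[Mg]Cl)(C(C)C)CC1=O | intermediate
16 | chloromagnesium (3R,4R)-4-[(chloromagnesio)oxy]-3-{[dimethyl(propan-2-yloxy)silyl]methyl}-2-methyl-4-(propan-2-yl)cyclopent-1-en-1-olate | CC1=C(O[Mg]Cl)C[C@@](O[Mg]Cl)(C(C)C)[C@@H]1C[Si](C)(C)OC(C)C | intermediate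
17 | (3R,4R)-3-{[dimethyl(propan-2-yloxy)silyl]methyl}-2-methyl-4-(propan-2-yl)-1,4-bis[(trimethylsilyl)oxy]cyclopent-1-ene | CC1=C(O[Si](C)(C)C)C[C@@](O[Si](C)(C)C)(C(C)C)[C@@H]1C[Si](C)(C)OC(C)C | intermediate
18 | prop-2-en-1-yl 4-methylbenzenesulfonate | C=CCOS(=O)(=O)c1ccc(C)cc1 | starting material
19 | potassium (3R,4R)-3-{[dimethyl(propan-2-yloxy)silyl]methyl}-2-methyl-4-(propan-2-yl)-4-[(trimethylsilyl)oxy]cyclopent-1-en-1-olate | CC1=C([O-])C[C@@](O[Si](C)(C)C)(C(C)C)[C@@H]1C[Si](C)(C)OC(C)C.[K+] | intermediate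
20 | (3R,4R)-3-{[dimethyl(propan-2-yloxy)silyl]methyl}-2-methyl-4-(propan-2-yl)-1-(prop-2-en-1-yloxy)-4-[(trimethylsilyl)oxy]cyclopent-1-ene | CC1=C(OCC=C)C[C@@](O[Si](C)(C)C)(C(C)C)[C@@H]1C[Si](C)(C)OC(C)C | intermediate
21 | (2R,3R,4R)-3-{[dimethyl(propan-2-yloxy)silyl]methyl}-2-methyl-4-(propan-2-yl)-2-(prop-2-en-1-yl)-4-[(trimethylsilyl)oxy]cyclopentan-1-one | C=CC[C@@]1(C)C(=O)C[C@@](O[Si](C)(C)C)(C(C)C)[C@@H]1C[Si](C)(C)OC(C)C | intermediate
22 | hydrogen peroxide | OO | starting material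
23 | (2R,3S,4R)-4-hydroxy-3-(hydroxymethyl)-2-methyl-4-(propan-2-yl)-2-(prop-2-en-1-yl)cyclopentan-1-one | C=CC[C@@]1(C)C(=O)C[C@@](O)(C(C)C)[C@@H]1CO | intermediate
24 | (1R,2R,5R)-5-hydroxy-2-methyl-3-oxo-5-(propan-2-yl)-2-(prop-2-en-1-yl)cyclopentane-1-carbaldehyde | C=CC[C@@]1(C)C(=O)C[C@@](O)(C(C)C)[C@@H]1C=O | intermediate
25 | tributyl(2-methylprop-2-en-1-yl)stannane | CCCC[Sn](CCCC)(CCCC)CC(C)=C | starting material
26 | (2R,3S,4R)-4-hydroxy-3-[(1S)-1-hydroxy-3-methylbut-3-en-1-yl]-2-methyl-4-(propan-2-yl)-2-(prop-2-en-1-yl)cyclopentan-1-one | C=CC[C@@]1(C)C(=O)C[C@@](O)(C(C)C)[C@@H]1[C@@H](O)CC(C)=C | intermediate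
27 | (3R,3aS,4S,8aR)-3,4-dihydroxy-6,8a-dimethyl-3-(propan-2-yl)-3,3a,4,5,8,8a-hexahydroazulen-1(2H)-one | O[C@H]1CC(C)=CC[C@@]2(C)C(=O)C[C@@](O)(C(C)C)[C@H]12 | intermediate
28 | 4-methoxybenzoyl chloride | COc1ccc(cc1)C(Cl)=O | starting material
29 | [(3R,3aS,4S,8aR)-3-hydroxy-6,8a-dimethyl-1-oxo-3-(propan-2-yl)-1,2,3,3a,4,5,8,8a-octahydroazulen-4-yl] 4-methoxybenzoate | COc1ccc(C(=O)O[C@H]2CC(C)=CC[C@@]3(C)C(=O)C[C@@](O)(C(C)C)[C@H]23)cc1 | target

## Step count and risks

Total step count: 11. Longest linear sequence: 11 (fully linear from 1).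

The three steps most likely to fail are 4, 5 and 9.

**The one-pot ozonolysis/aldol condensation (step 4).** The free hydroxy keto aldehyde 10 can undergo retro-aldol or acyloin-type reactions before it cyclises. The fallback closes ring A at the carboxylic oxidation level and sets out from 6. Ozonolysis (O3, CH2Cl2, −78 °C; Me2S) gives (2R,5R)-2-tert-butyl-5-(2-oxobutyl)-5-(propan-2-yl)-1,3-dioxolan-4-one F1. LiN(SiMe3)2 (THF, −78 → 0 °C) then drives an intramolecular Claisen (Dieckmann-type) acylation of the ketone enolate by the dioxolanone carbonyl, with loss of pivalaldehyde, to (4R)-4-hydroxy-2-methyl-4-(propan-2-yl)cyclopentane-1,3-dione F2. Acid-catalysed O-methylation at the less hindered carbonyl (MeOH, HC(OMe)3, TsOH) gives the vinylogous ester (5R)-5-hydroxy-3-methoxy-2-methyl-5-(propan-2-yl)cyclopent-2-en-1-one F3. Stork–Danheiser reduction and transposition (iBu2AlH, then aq. HCl) comes back to the route at 11.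

**The conjugate addition next to the fully substituted carbinol carbon (step 5).** It may be slow or take the wrong face. The fallback delivers the carbon intramolecularly from the C3 oxygen and sets out from 11. Silylation with (bromomethyl)chlorodimethylsilane (Et3N, DMAP, CH2Cl2) gives (4R)-4-{[(bromomethyl)dimethylsilyl]oxy}-2-methyl-4-(propan-2-yl)cyclopent-2-en-1-one F4. A Stork–Nishiyama silicon-tethered 5-exo radical cyclisation is run with allyltributylstannane as chain carrier (AIBN, PhH, 80 °C). It bonds the CH2 to C3a necessarily cis to the oxygen, and the resulting α-keto radical is allylated on the open face, giving (3aR,4R,6aR)-2,2,4-trimethyl-6a-(propan-2-yl)-4-(prop-2-en-1-yl)hexahydro-5H-cyclopenta[d][1,2]oxasilol-5-one F5. Tamao–Fleming oxidation (KF, KHCO3, H2O2, THF/MeOH) returns to the route at 23, so this path also replaces step 6.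

**The methallylation (step 9).** It depends on the magnesium chelate to set C4. If the C4 epimer predominates (it can be made on purpose with the non-chelating BF3·OEt2), the fallback sets out from 24. It carries (2R,3S,4R)-4-hydroxy-3-[(1R)-1-hydroxy-3-methylbut-3-en-1-yl]-2-methyl-4-(propan-2-yl)-2-(prop-2-en-1-yl)cyclopentan-1-one F6 through the same ring-closing metathesis to (3R,3aS,4R,8aR)-3,4-dihydroxy-6,8a-dimethyl-3-(propan-2-yl)-3,3a,4,5,8,8a-hexahydroazulen-1(2H)-one F7. A Mitsunobu esterification with 4-methoxybenzoic acid (PPh3, diisopropyl azodicarboxylate, PhMe) then inverts C4 and comes back to the route directly at 29.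

## Further compounds

F1 | step 4 | (2R,5R)-2-tert-butyl-5-(2-oxobutyl)-5-(propan-2-yl)-1,3-dioxolan-4-one | CC(C)[C@@]1(CC(=O)CC)O[C@@H](C(C)(C)C)OC1=O
F2 | step 4 | (4R)-4-hydroxy-2-methyl-4-(propan-2-yl)cyclopentane-1,3-dione | CC1C(=O)C[C@@](O)(C(C)C)C1=O
F3 | step 4 | (5R)-5-hydroxy-3-methoxy-2-methyl-5-(propan-2-yl)cyclopent-2-en-1-one | COC1=C(C)C(=O)[C@](O)(C(C)C)C1
F4 | step 5 | (4R)-4-{[(bromomethyl)dimethylsilyl]oxy}-2-methyl-4-(propan-2-yl)cyclopent-2-en-1-one | CC1=C[C@](O[Si](C)(C)CBr)(C(C)C)CC1=O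
F5 | step 5 | (3aR,4R,6aR)-2,2,4-trimethyl-6a-(propan-2-yl)-4-(prop-2-en-1-yl)hexahydro-5H-cyclopenta[d][1,2]oxasilol-5-one | C=CC[C@@]1(C)C(=O)C[C@]2(C(C)C)O[Si](C)(C)C[C@H]12
F6 | step 9 | (2R,3S,4R)-4-hydroxy-3-[(1R)-1-hydroxy-3-methylbut-3-en-1-yl]-2-methyl-4-(propan-2-yl)-2-(prop-2-en-1-yl)cyclopentan-1-one | C=CC[C@@]1(C)C(=O)C[C@@](O)(C(C)C)[C@@H]1[C@H](O)CC(C)=C
F7 | step 9 | (3R,3aS,4R,8aR)-3,4-dihydroxy-6,8a-dimethyl-3-(propan-2-yl)-3,3a,4,5,8,8a-hexahydroazulen-1(2H)-one | O[C@@H]1CC(C)=CC[C@@]2(C)C(=O)C[C@@](O)(C(C)C)[C@H]12
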